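**Strategy.** The isoflavan is cut at C4–C4a and at C3–H. C3 of ring C lies between two methylenes, C2 (on O1) and C4 (on C4a of ring A), so ring C unfolds to a 2-(ring B)allyl ether of a ring-A 2-bromophenol whose terminal olefin carbon is the future C4. One flask operation, cobalt-catalysed enantioselective anti-Markovnikov hydroboration followed by palladium-catalysed B-alkyl Suzuki closure, sets the C3 stereocentre and closes ring C. Both aryl halves come from 4-bromoresorcinol through one aryl 1,1-dimethylpropargyl ether: heating gives the ring-B chromene, semi-hydrogenation and Claisen rearrangement give the ring-A prenyl group. The two phenols (O7, O4′) are carried as TIPS ethers.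

Key step: step 12

Remarks on the chemistry
- L is the iminopyridine–oxazoline ligand 2-[1-(2,6-diisopropylphenylimino)ethyl]-6-(4-tert-butyl-4,5-dihydro-1,3-oxazol-2-yl)pyridine, used as its CoCl2 complex. The antipode is the one that delivers hydride to the Si face of the internal olefin carbon (future C3), which gives 3R. The sense of induction is assumed to follow that of α-alkylstyrenes, the aryloxymethyl arm taking the place of the alkyl group.
- A 3-methylbut-2-enyl aryl ether would give the reverse-prenyl isomer on [3,3] shift, so the 1,1-dimethylallyl ether is the Claisen substrate.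
- Ring A is built from 4-bromoresorcinol and O1 is introduced next to bromine as a boronate, which fixes the positions of Br, OMe, prenyl and OTIPS without any statistical protection.

**Step 1**
Reactants: 1 4-bromoresorcinol
Product: 2 2-bromo-5-(triisopropylsilyloxy)phenol
Conditions: TIPSCl (1.05 equiv), imidazole, CH2Cl2, −20 → 0 °C
Reagents that add atoms: chlorotri(propan-2-yl)silane (TIPSCl), CC(C)[Si](Cl)(C(C)C)C(C)C
Why: Regioselective O-silylation; the bulky silyl chloride should react at the hydroxyl para to bromine, which has two free ortho positions, faster than at the hydroxyl beside bromine.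

**Step 2**
Reactants: 2 2-bromo-5-(triisopropylsilyloxy)phenol; 3 3-chloro-3-methylbut-1-yne
Product: 4 [4-bromo-3-(2-methylbut-3-yn-2-yloxy)phenoxy]tri(propan-2-yl)silane
Conditions: DBU, CuCl2·2H2O (cat.), MeCN, 0 °C → rt
Reagents that add atoms: none
Why: Copper-catalysed propargylic etherification of a phenol with a tertiary propargylic chloride, the standard entry to aryl 1,1-dimethylpropargyl ethers.

**Step 3**
Reactants: 4 [4-bromo-3-(2-methylbut-3-yn-2-yloxy)phenoxy]tri(propan-2-yl)silane
Product: 5 8-bromo-2,2-dimethyl-5-(triisopropylsilyloxy)-2H-chromene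
Conditions: PhNEt2, 170 °C
Reagents that add atoms: none
Why: Thermal aryl propargyl ether rearrangement (propargyl Claisen, 1,5-hydrogen shift, 6π-electrocyclisation); bromine blocks one ortho carbon, so the pyran ring can close only onto the carbon between the two oxygens.

**Step 4**
Reactants: 5 8-bromo-2,2-dimethyl-5-(triisopropylsilyloxy)-2H-chromene
Product: 7 2-[2,2-dimethyl-5-(triisopropylsilyloxy)-2H-chromen-8-yl]-4,4,5,5-tetramethyl-1,3,2-dioxaborolane, via 8-lithiochromene 6 (not isolated)
Conditions: n-BuLi, THF, −78 °C; then iPrOBpin, −78 °C → rt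
Reagents that add atoms: 2-isopropoxy-4,4,5,5-tetramethyl-1,3,2-dioxaborolane (iPrOBpin), CC(C)OB1OC(C)(C)C(C)(C)O1
Why: Bromine–lithium exchange and borylation of the aryllithium; the silyl ether is para to the carbanion, so no silyl migration is possible.

**Step 5**
Reactants: 7 2-[2,2-dimethyl-5-(triisopropylsilyloxy)-2H-chromen-8-yl]-4,4,5,5-tetramethyl-1,3,2-dioxaborolane; 8 2-bromoprop-2-en-1-ol
Product: 9 2-[2,2-dimethyl-5-(triisopropylsilyloxy)-2H-chromen-8-yl]prop-2-en-1-ol
Conditions: Pd(dppf)Cl2 (3 mol%), K2CO3, 1,4-dioxane/H2O, 70 °C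
Reagents that add atoms: none
Why: Suzuki–Miyaura coupling of an arylboronate with a vinyl bromide, which tolerates the free allylic hydroxyl.

**Step 6**
Reactants: 4 [4-bromo-3-(2-methylbut-3-yn-2-yloxy)phenoxy]tri(propan-2-yl)silane
Product: 10 [4-bromo-3-(2-methylbut-3-en-2-yloxy)phenoxy]tri(propan-2-yl)silane
Conditions: H2 (1 atm), Pd/CaCO3 poisoned with Pb(OAc)2, quinoline, EtOAc, rt
Reagents that add atoms: none
Why: Lindlar semi-hydrogenation of the terminal alkyne to the alkene, which should leave the aryl bromide untouched.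

**Step 7**
Reactants: 10 [4-bromo-3-(2-methylbut-3-en-2-yloxy)phenoxy]tri(propan-2-yl)silane
Product: 13 2-[2-bromo-3-(2-methylbut-3-en-2-yloxy)-5-(triisopropylsilyloxy)phenyl]-4,4,5,5-tetramethyl-1,3,2-dioxaborolane, via aryllithium 11 (not isolated), via lithium aryltriisopropoxyborate 12 (not isolated)
Conditions: lithium 2,2,6,6-tetramethylpiperidide (LiTMP), B(OiPr)3 present from the start, THF, −78 °C; then pinacol, AcOH, rt
Reagents that add atoms: triisopropyl borate, CC(C)OB(OC(C)C)OC(C)C; pinacol, CC(C)(O)C(C)(C)O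
Why: Halogen-directed ortho-lithiation with in situ borate trapping; the C–H beside bromine is the only acidified and accessible one (the C–H between the two oxygens is shielded by the tertiary ether and the silyl group), and immediate capture by the borate should forestall aryne formation.

**Step 8**
Reactants: 13 2-[2-bromo-3-(2-methylbut-3-en-2-yloxy)-5-(triisopropylsilyloxy)phenyl]-4,4,5,5-tetramethyl-1,3,2-dioxaborolane
Product: 14 2-bromo-6-(3-methylbut-2-en-1-yl)-3-(4,4,5,5-tetramethyl-1,3,2-dioxaborolan-2-yl)-5-(triisopropylsilyloxy)phenol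
Conditions: o-xylene, 130 °C
Reagents that add atoms: none
Why: Aromatic Claisen rearrangement of the 1,1-dimethylallyl ether; the [3,3] shift inverts the allyl unit to the prenyl group and, with bromine on the other ortho carbon, can end only on the carbon between the two oxygens.

**Step 9**
Reactants: 14 2-bromo-6-(3-methylbut-2-en-1-yl)-3-(4,4,5,5-tetramethyl-1,3,2-dioxaborolan-2-yl)-5-(triisopropylsilyloxy)phenol
Product: 15 2-[2-bromo-3-methoxy-4-(3-methylbut-2-en-1-yl)-5-(triisopropylsilyloxy)phenyl]-4,4,5,5-tetramethyl-1,3,2-dioxaborolane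
Conditions: MeI, K2CO3, acetone, 45 °C
Reagents that add atoms: iodomethane, CI
Why: Williamson O-methylation of the only free phenol; the pinacol boronate, which masks the future O1, is inert to anhydrous carbonate.

**Step 10**
Reactants: 15 2-[2-bromo-3-methoxy-4-(3-methylbut-2-en-1-yl)-5-(triisopropylsilyloxy)phenyl]-4,4,5,5-tetramethyl-1,3,2-dioxaborolane
Product: 16 2-bromo-3-methoxy-4-(3-methylbut-2-en-1-yl)-5-(triisopropylsilyloxy)phenol
Conditions: H2O2 (30% aq.), NaOH (1 equiv), THF, 0 °C
Reagents that add atoms: hydrogen peroxide, OO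
Why: Oxidation of the aryl pinacol boronate to the phenol (boron-to-oxygen 1,2-aryl shift); nucleophilic peroxide should not touch the trisubstituted olefin.

**Step 11**
Reactants: 16 2-bromo-3-methoxy-4-(3-methylbut-2-en-1-yl)-5-(triisopropylsilyloxy)phenol; 9 2-[2,2-dimethyl-5-(triisopropylsilyloxy)-2H-chromen-8-yl]prop-2-en-1-ol
Product: 17 8-{3-[2-bromo-3-methoxy-4-(3-methylbut-2-en-1-yl)-5-(triisopropylsilyloxy)phenoxy]prop-1-en-2-yl}-2,2-dimethyl-5-(triisopropylsilyloxy)-2H-chromene
Conditions: PPh3, DIAD, THF, 0 °C → rt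
Reagents that add atoms: none
Why: Mitsunobu etherification of the acidic ortho-bromophenol with a primary allylic alcohol; attack at either terminus of the symmetrical 2-arylallyl unit gives the same ether.

**Step 12**
Reactants: 17 8-{3-[2-bromo-3-methoxy-4-(3-methylbut-2-en-1-yl)-5-(triisopropylsilyloxy)phenoxy]prop-1-en-2-yl}-2,2-dimethyl-5-(triisopropylsilyloxy)-2H-chromene
Product: 19 (3R)-3-[2,2-dimethyl-5-(triisopropylsilyloxy)-2H-chromen-8-yl]-5-methoxy-6-(3-methylbut-2-en-1-yl)-7-(triisopropylsilyloxy)chromane, via primary alkylboronate 18 (not isolated)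
Conditions: (L)CoCl2 (5 mol%), NaBHEt3 (10 mol%), HBpin (1.2 equiv), THF, rt; then Pd(OAc)2 (5 mol%), RuPhos (10 mol%), aq. K3PO4, toluene, 90 °C
Reagents that add atoms: none
Why: NaBHEt3 converts the cobalt dichloride complex into a cobalt hydride that inserts the 1,1-disubstituted olefin with cobalt on the terminal carbon and hydrogen on C3, exchange with HBpin releases boronate 18, and after addition of the palladium system zerovalent palladium inserts into the C4a–Br bond, the phosphate-activated alkylboronate transmetalates and reductive elimination forms C4–C4a. The closest known reactions are the cobalt/iminopyridine–oxazoline-catalysed enantioselective anti-Markovnikov hydroboration of α-alkylstyrenes and the B-alkyl Suzuki–Miyaura coupling of primary alkyl pinacol boronates with hindered aryl bromides under Pd(OAc)2/RuPhos, run here one after the other in one flask. Ring C closes as a six-membered ring by intramolecular C(sp3)–C(sp2) cross-coupling, the bond arising by reductive elimination from a seven-membered palladacycle. The C3 stereocentre is set under catalyst control in the hydride-transfer step (the ligand tells ring B from the aryloxymethyl arm, and Si-face delivery gives 3R) and, being β to boron, is not touched during the coupling. The step needs chemoselectivity for the terminal olefin over the trisubstituted prenyl olefin and the chromene olefin, secured by their higher substitution and by the quaternary carbon beside the chromene double bond, and anti-Markovnikov regioselectivity, which leaves O1 on the carbon γ to the metal so that aryloxide elimination has no β-leaving group. The aryl bromide, flanked by OMe and the ether oxygen, is expected to pass the cobalt stage unchanged and is then the only site open to palladium.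

**Step 13**
Reactants: 19 (3R)-3-[2,2-dimethyl-5-(triisopropylsilyloxy)-2H-chromen-8-yl]-5-methoxy-6-(3-methylbut-2-en-1-yl)-7-(triisopropylsilyloxy)chromane
Product: 20 (3R)-3-(5-hydroxy-2,2-dimethyl-2H-chromen-8-yl)-5-methoxy-6-(3-methylbut-2-en-1-yl)chroman-7-ol
Conditions: Bu4NF (2.5 equiv), THF, 0 °C; aq. NH4Cl work-up
Reagents that add atoms: none
Why: Fluoride-induced cleavage of both aryl silyl ethers under non-acidic conditions, which should leave the prenyl and chromene olefins and the C3 stereocentre untouched.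

**Compound list**
1 | 4-bromoresorcinol (4-bromobenzene-1,3-diol) | Oc1ccc(Br)c(O)c1 | starting material
2 | 2-bromo-5-(triisopropylsilyloxy)phenol | Oc1cc(O[Si](C(C)C)(C(C)C)C(C)C)ccc1Br | intermediate
3 | 3-chloro-3-methylbut-1-yne | CC(C)(Cl)C#C | starting material
4 | [4-bromo-3-(2-methylbut-3-yn-2-yloxy)phenoxy]tri(propan-2-yl)silane | C#CC(C)(C)Oc1cc(O[Si](C(C)C)(C(C)C)C(C)C)ccc1Br | intermediate
5 | 8-bromo-2,2-dimethyl-5-(triisopropylsilyloxy)-2H-chromene | CC1(C)C=Cc2c(O[Si](C(C)C)(C(C)C)C(C)C)ccc(Br)c2O1 | intermediate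
6 | 8-lithio-2,2-dimethyl-5-(triisopropylsilyloxy)-2H-chromene | [Li]c1ccc(O[Si](C(C)C)(C(C)C)C(C)C)c2C=CC(C)(C)Oc12 | intermediate
7 | 2-[2,2-dimethyl-5-(triisopropylsilyloxy)-2H-chromen-8-yl]-4,4,5,5-tetramethyl-1,3,2-dioxaborolane | CC1(C)C=Cc2c(O[Si](C(C)C)(C(C)C)C(C)C)ccc(B3OC(C)(C)C(C)(C)O3)c2O1 | intermediate
8 | 2-bromoprop-2-en-1-ol | OCC(Br)=C | starting material
9 | 2-[2,2-dimethyl-5-(triisopropylsilyloxy)-2H-chromen-8-yl]prop-2-en-1-ol | OCC(=C)c1ccc(O[Si](C(C)C)(C(C)C)C(C)C)c2C=CC(C)(C)Oc12 | intermediate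
10 | [4-bromo-3-(2-methylbut-3-en-2-yloxy)phenoxy]tri(propan-2-yl)silane | C=CC(C)(C)Oc1cc(O[Si](C(C)C)(C(C)C)C(C)C)ccc1Br | intermediate
11 | [2-bromo-3-(2-methylbut-3-en-2-yloxy)-5-(triisopropylsilyloxy)phenyl]lithium | C=CC(C)(C)Oc1cc(O[Si](C(C)C)(C(C)C)C(C)C)cc([Li])c1Br | intermediate
12 | lithium [2-bromo-3-(2-methylbut-3-en-2-yloxy)-5-(triisopropylsilyloxy)phenyl]tri(propan-2-yloxy)borate | [Li+].C=CC(C)(C)Oc1cc(O[Si](C(C)C)(C(C)C)C(C)C)cc([B-](OC(C)C)(OC(C)C)OC(C)C)c1Br | intermediate
13 | 2-[2-bromo-3-(2-methylbut-3-en-2-yloxy)-5-(triisopropylsilyloxy)phenyl]-4,4,5,5-tetramethyl-1,3,2-dioxaborolane | C=CC(C)(C)Oc1cc(O[Si](C(C)C)(C(C)C)C(C)C)cc(B2OC(C)(C)C(C)(C)O2)c1Br | intermediate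
14 | 2-bromo-6-(3-methylbut-2-en-1-yl)-3-(4,4,5,5-tetramethyl-1,3,2-dioxaborolan-2-yl)-5-(triisopropylsilyloxy)phenol | Oc1c(CC=C(C)C)c(O[Si](C(C)C)(C(C)C)C(C)C)cc(B2OC(C)(C)C(C)(C)O2)c1Br | intermediate
15 | 2-[2-bromo-3-methoxy-4-(3-methylbut-2-en-1-yl)-5-(triisopropylsilyloxy)phenyl]-4,4,5,5-tetramethyl-1,3,2-dioxaborolane | COc1c(CC=C(C)C)c(O[Si](C(C)C)(C(C)C)C(C)C)cc(B2OC(C)(C)C(C)(C)O2)c1Br | intermediate
16 | 2-bromo-3-methoxy-4-(3-methylbut-2-en-1-yl)-5-(triisopropylsilyloxy)phenol | COc1c(CC=C(C)C)c(O[Si](C(C)C)(C(C)C)C(C)C)cc(O)c1Br | intermediate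
17 | 8-{3-[2-bromo-3-methoxy-4-(3-methylbut-2-en-1-yl)-5-(triisopropylsilyloxy)phenoxy]prop-1-en-2-yl}-2,2-dimethyl-5-(triisopropylsilyloxy)-2H-chromene | COc1c(CC=C(C)C)c(O[Si](C(C)C)(C(C)C)C(C)C)cc(OCC(=C)c2ccc(O[Si](C(C)C)(C(C)C)C(C)C)c3c2OC(C)(C)C=C3)c1Br | intermediate
18 | 8-{(2R)-1-[2-bromo-3-methoxy-4-(3-methylbut-2-en-1-yl)-5-(triisopropylsilyloxy)phenoxy]-3-(4,4,5,5-tetramethyl-1,3,2-dioxaborolan-2-yl)propan-2-yl}-2,2-dimethyl-5-(triisopropylsilyloxy)-2H-chromene | COc1c(CC=C(C)C)c(O[Si](C(C)C)(C(C)C)C(C)C)cc(OC[C@H](CB4OC(C)(C)C(C)(C)O4)c2ccc(O[Si](C(C)C)(C(C)C)C(C)C)c3c2OC(C)(C)C=C3)c1Br | intermediate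
19 | (3R)-3-[2,2-dimethyl-5-(triisopropylsilyloxy)-2H-chromen-8-yl]-5-methoxy-6-(3-methylbut-2-en-1-yl)-7-(triisopropylsilyloxy)chromane | COc1c(CC=C(C)C)c(O[Si](C(C)C)(C(C)C)C(C)C)cc2c1C[C@H](c1ccc(O[Si](C(C)C)(C(C)C)C(C)C)c3c1OC(C)(C)C=C3)CO2 | intermediate
20 | (3R)-3-(5-hydroxy-2,2-dimethyl-2H-chromen-8-yl)-5-methoxy-6-(3-methylbut-2-en-1-yl)chroman-7-ol | COc1c(CC=C(C)C)c(O)cc2c1C[C@H](c1ccc(O)c3c1OC(C)(C)C=C3)CO2 | target

**Step count.** Total: 13 steps. Longest linear sequence: 10 steps (steps 1, 2, 6, 7, 8, 9, 10, 11, 12, 13) from 4-bromoresorcinol.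

**Steps most likely to fail**

Step 12. The ortho oxygen on ring B may weaken the facial discrimination of the cobalt hydride. A Markovnikov insertion would put the aryloxy group β to cobalt and could cleave the allyl ether. The pinacol boronate may also transmetalate slowly. The fallback sets out from 17 and gives up asymmetric catalysis. Hydroboration with 9-BBN (THF, rt) should give the racemic B-alkyl-9-borabicyclononane adduct F1. Addition of Pd(dppf)Cl2 and aqueous K3PO4 to the same flask (the classical B-alkyl Suzuki cyclisation) should close ring C to the racemic bis-silyl isoflavan F2. Preparative HPLC on a chiral stationary phase then separates 19 from its (3S) mirror image F3, and the route resumes at 19.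

Step 7. Deprotonation may occur at another site, or the ortho-bromoaryllithium may lose LiBr to an aryne before the borate captures it. The fallback sets out from 10 and places boron by sterically governed C–H activation. Claisen rearrangement first (o-xylene, 130 °C) gives the prenylphenol 6-bromo-2-(3-methylbut-2-en-1-yl)-3-(triisopropylsilyloxy)phenol F4. Methylation (MeI, K2CO3, acetone) gives the bromoanisole [4-bromo-3-methoxy-2-(3-methylbut-2-en-1-yl)phenoxy]tri(propan-2-yl)silane F5. Iridium-catalysed borylation ([Ir(OMe)(cod)]2, 4,4′-di-tert-butyl-2,2′-bipyridine, B2pin2, THF, 80 °C) should then take the ring hydrogen beside bromine. The other ring hydrogen is shielded because the silyl group, pushed by the prenyl group, leans over it. This gives 15, where the route resumes.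

Step 5. The electron-rich ortho-alkoxy arylboronate may protodeboronate, or the bromoallyl alcohol may decompose by elimination at the vinylpalladium stage. The fallback sets out from 5 and builds the allyl alcohol by carbonyl chemistry. Aryllithium 6, made as in step 4, is added to 2-(tert-butyldimethylsilyloxy)-N-methoxy-N-methylacetamide (a Weinreb amide) to give the ketone 2-(tert-butyldimethylsilyloxy)-1-[2,2-dimethyl-5-(triisopropylsilyloxy)-2H-chromen-8-yl]ethan-1-one F6. Wittig methylenation (Ph3P=CH2, THF) gives the silyl ether tert-butyl({2-[2,2-dimethyl-5-(triisopropylsilyloxy)-2H-chromen-8-yl]prop-2-en-1-yl}oxy)dimethylsilane F7. PPTS in MeOH removes the primary alkyl silyl group, the aryl silyl ether being stable to it, and gives 9.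

**Further compounds**
F1 | step 12 | racemic 9-{3-[2-bromo-3-methoxy-4-(3-methylbut-2-en-1-yl)-5-(triisopropylsilyloxy)phenoxy]-2-[2,2-dimethyl-5-(triisopropylsilyloxy)-2H-chromen-8-yl]propyl}-9-borabicyclo[3.3.1]nonane | COc1c(CC=C(C)C)c(O[Si](C(C)C)(C(C)C)C(C)C)cc(OCC(CB4C5CCCC4CCC5)c2ccc(O[Si](C(C)C)(C(C)C)C(C)C)c3c2OC(C)(C)C=C3)c1Br
F2 | step 12 | racemic 3-[2,2-dimethyl-5-(triisopropylsilyloxy)-2H-chromen-8-yl]-5-methoxy-6-(3-methylbut-2-en-1-yl)-7-(triisopropylsilyloxy)chromane | COc1c(CC=C(C)C)c(O[Si](C(C)C)(C(C)C)C(C)C)cc2c1CC(c1ccc(O[Si](C(C)C)(C(C)C)C(C)C)c3c1OC(C)(C)C=C3)CO2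
F3 | step 12 | (3S)-3-[2,2-dimethyl-5-(triisopropylsilyloxy)-2H-chromen-8-yl]-5-methoxy-6-(3-methylbut-2-en-1-yl)-7-(triisopropylsilyloxy)chromane | COc1c(CC=C(C)C)c(O[Si](C(C)C)(C(C)C)C(C)C)cc2c1C[C@@H](c1ccc(O[Si](C(C)C)(C(C)C)C(C)C)c3c1OC(C)(C)C=C3)CO2
F4 | step 7 | 6-bromo-2-(3-methylbut-2-en-1-yl)-3-(triisopropylsilyloxy)phenol | Oc1c(CC=C(C)C)c(O[Si](C(C)C)(C(C)C)C(C)C)ccc1Br
F5 | step 7 | [4-bromo-3-methoxy-2-(3-methylbut-2-en-1-yl)phenoxy]tri(propan-2-yl)silane | COc1c(CC=C(C)C)c(O[Si](C(C)C)(C(C)C)C(C)C)ccc1Br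
F6 | step 5 | 2-(tert-butyldimethylsilyloxy)-1-[2,2-dimethyl-5-(triisopropylsilyloxy)-2H-chromen-8-yl]ethan-1-one | CC(C)(C)[Si](C)(C)OCC(=O)c1ccc(O[Si](C(C)C)(C(C)C)C(C)C)c2C=CC(C)(C)Oc12
F7 | step 5 | tert-butyl({2-[2,2-dimethyl-5-(triisopropylsilyloxy)-2H-chromen-8-yl]prop-2-en-1-yl}oxy)dimethylsilane | CC(C)(C)[Si](C)(C)OCC(=C)c1ccc(O[Si](C(C)C)(C(C)C)C(C)C)c2C=CC(C)(C)Oc12
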